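**Retrosynthetic overview**

1. Odoratisol A ⇒ the same trans-dihydrobenzofuran carrying a C5 aldehyde; the (E)-propenyl group is made last by Julia–Kocienski olefination.
2. Dihydrofuran ring ⇒ O1–C2 bond: chiral-acid hydroalkoxylation of an (E)-2-hydroxy-α-methylstilbene through a p-quinone methide. Protonation sets C3, the C–O closure sets C2 (trans).
3. Stilbene ⇒ Suzuki coupling of 5-iodovanillin with a (Z)-β-boryl styrene.
4. Boryl styrene ⇒ Cu-catalysed borylation of 4-(prop-1-ynyl)syringol ⇐ Sonogashira coupling of 4-bromo-2,6-dimethoxyphenol with propyne.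
5. Ring order: both benzene rings are bought; the dihydrofuran is the only ring formed (step 4). No protecting groups are used.

Assumption: the sense of induction of the chiral acid in step 4 cannot be predicted on paper, so the catalyst enantiomer is taken to be the one that delivers the (2S,3S) series, as checked in a first run.

**Route**

Step 1
Reactants: 1 4-bromo-2,6-dimethoxyphenol; 2 propyne
Product: 3 2,6-dimethoxy-4-(prop-1-yn-1-yl)phenol
Conditions: propyne (3 equiv, THF solution), PdCl2(MeCN)2 (2 mol %), XPhos (6 mol %), Cs2CO3 (3 equiv), MeCN, 70 °C, sealed tube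
Reagents that add atoms: none
Why: Copper-free Sonogashira coupling; the bulky electron-rich phosphine allows oxidative addition into the electron-rich aryl bromide (present as phenoxide) and the absence of copper avoids alkyne homocoupling.

Step 2
Reactants: 3 2,6-dimethoxy-4-(prop-1-yn-1-yl)phenol
Product: 4 2,6-dimethoxy-4-[(Z)-2-(4,4,5,5-tetramethyl-1,3,2-dioxaborolan-2-yl)prop-1-en-1-yl]phenol (aryl and boron trans)
Conditions: B2pin2 (1.3 equiv), CuCl (5 mol %), P(p-tol)3 (6 mol %), NaOtBu (15 mol %), MeOH (4 equiv), THF, rt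
Reagents that add atoms: bis(pinacolato)diboron, CC1(C)OB(OC1(C)C)B1OC(C)(C)C(C)(C)O1
Why: Copper-catalysed alkyne hydroboration (syn-borylcupration, then protonolysis by MeOH with retention) places boron on the carbon remote from the aryl group and copper on the benzylic carbon, so H and B are added cis and the alkene geometry is fixed.

Step 3
Reactants: 4 2,6-dimethoxy-4-[(Z)-2-(4,4,5,5-tetramethyl-1,3,2-dioxaborolan-2-yl)prop-1-en-1-yl]phenol; 5 5-iodovanillin (4-hydroxy-3-iodo-5-methoxybenzaldehyde)
Product: 6 4-hydroxy-3-[(E)-1-(4-hydroxy-3,5-dimethoxyphenyl)prop-1-en-2-yl]-5-methoxybenzaldehyde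
Conditions: Pd(dppf)Cl2 (3 mol %), K2CO3 (3 equiv), dioxane/H2O 4:1, 70 °C
Reagents that add atoms: none
Why: Suzuki–Miyaura coupling proceeds with retention at the alkenyl boronate, so the two aryl groups end up trans (E), and free phenols and the aldehyde are tolerated under aqueous carbonate.

Step 4
Reactants: 6 4-hydroxy-3-[(E)-1-(4-hydroxy-3,5-dimethoxyphenyl)prop-1-en-2-yl]-5-methoxybenzaldehyde
Product: 8 (2S,3S)-2-(4-hydroxy-3,5-dimethoxyphenyl)-7-methoxy-3-methyl-2,3-dihydro-1-benzofuran-5-carbaldehyde, via p-quinone methide 7 (not isolated)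
Conditions: 3,3′-bis(2,4,6-triisopropylphenyl)-H8-BINOL N-triflyl phosphoramide (5 mol %, the enantiomer required for 8), CHCl3 (0.02 M), 5 Å MS, −30 → 0 °C
Reagents that add atoms: none
Why: Proposed new method: the confined chiral acid transfers its proton to the methyl-bearing alkene carbon of the 4-hydroxystilbene from one face while its basic site holds the ring-A OH, which gives the ion-paired p-quinone methide 7 and sets C3; the held phenol then adds 5-exo to the methide carbon (oxa-1,6-addition) anti to the methyl group, which forms O1–C2 and sets C2 trans (also the thermodynamic isomer, as closure is reversible through 7), and the formyl group para to the ring-A OH disfavours the competing o-quinone methide; closest known reaction types are chiral Brønsted acid catalysed intramolecular alkene hydroalkoxylation and acid-catalysed additions to p-quinone methides formed in situ from 4-vinylphenols, and the same trans-selective closure is the last event of the biomimetic phenylcoumaran synthesis.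

Step 5
Reactants: 8 (2S,3S)-2-(4-hydroxy-3,5-dimethoxyphenyl)-7-methoxy-3-methyl-2,3-dihydro-1-benzofuran-5-carbaldehyde
Product: 10 odoratisol A, via β-hydroxy sulfone adduct 9 (not isolated)
Conditions: EtSO2PT (1.5 equiv), KHMDS (2.7 equiv, added to the mixture of 8 and sulfone), DME, −60 °C → rt; aq NH4Cl
Reagents that add atoms: 5-(ethylsulfonyl)-1-phenyl-1H-tetrazole, CCS(=O)(=O)c1nnnn1-c1ccccc1
Why: Julia–Kocienski olefination, in which the metalated tetrazolyl sulfone adds to the aldehyde and Smiles rearrangement with loss of SO2 and tetrazololate gives the (E)-propenyl group; the phenol is carried as its phenoxide at low temperature and C2/C3 are not touched.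

**Compound list**

1 | 4-bromo-2,6-dimethoxyphenol | COc1cc(Br)cc(OC)c1O | starting material
2 | propyne | CC#C | starting material
3 | 2,6-dimethoxy-4-(prop-1-yn-1-yl)phenol | CC#Cc1cc(OC)c(O)c(OC)c1 | intermediate
4 | 2,6-dimethoxy-4-[(Z)-2-(4,4,5,5-tetramethyl-1,3,2-dioxaborolan-2-yl)prop-1-en-1-yl]phenol | C/C(B1OC(C)(C)C(C)(C)O1)=C\c1cc(OC)c(O)c(OC)c1 | intermediate
5 | 5-iodovanillin (4-hydroxy-3-iodo-5-methoxybenzaldehyde) | COc1cc(C=O)cc(I)c1O | starting material
6 | 4-hydroxy-3-[(E)-1-(4-hydroxy-3,5-dimethoxyphenyl)prop-1-en-2-yl]-5-methoxybenzaldehyde | C/C(c1cc(C=O)cc(OC)c1O)=C\c1cc(OC)c(O)c(OC)c1 | intermediate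
7 | 3-[(2R)-1-(3,5-dimethoxy-4-oxocyclohexa-2,5-dien-1-ylidene)propan-2-yl]-4-hydroxy-5-methoxybenzaldehyde (p-quinone methide; same spatial arrangement as C3 of 8, descriptor changes by CIP priority only) | O=Cc1cc(OC)c(O)c(c1)[C@H](C)C=C1C=C(OC)C(=O)C(OC)=C1 | intermediate
8 | (2S,3S)-2-(4-hydroxy-3,5-dimethoxyphenyl)-7-methoxy-3-methyl-2,3-dihydro-1-benzofuran-5-carbaldehyde | O=Cc1cc(OC)c2c(c1)[C@H](C)[C@@H](c1cc(OC)c(O)c(OC)c1)O2 | intermediate
9 | 4-[(2S,3S)-5-{1-hydroxy-2-[(1-phenyl-1H-tetrazol-5-yl)sulfonyl]propyl}-7-methoxy-3-methyl-2,3-dihydro-1-benzofuran-2-yl]-2,6-dimethoxyphenol (β-hydroxy sulfone adduct, drawn neutral; the two new centres are a mixture) | CC(S(=O)(=O)c1nnnn1-c1ccccc1)C(O)c1cc(OC)c2c(c1)[C@H](C)[C@@H](c1cc(OC)c(O)c(OC)c1)O2 | intermediate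
10 | odoratisol A, 4-[(2S,3S)-7-methoxy-3-methyl-5-[(E)-prop-1-en-1-yl]-2,3-dihydro-1-benzofuran-2-yl]-2,6-dimethoxyphenol | C/C=C/c1cc(OC)c2c(c1)[C@H](C)[C@@H](c1cc(OC)c(O)c(OC)c1)O2 | target

**Step count and risks**

Total step count: 5. Longest linear sequence: 5 steps (1 → 3 → 4 → 6 → 8 → 10).

Three steps most likely to fail:

Step 4 (the proposed new hydroalkoxylation). Risks are low enantioselectivity in the protonation, E/Z or positional alkene isomerisation through the ring-A o-quinone methide, and erosion of ee if ring closure and protonation become reversible. Fallback with known chemistry, setting out from 6: iridium-catalysed asymmetric hydrogenation of the (E)-α-methylstilbene unit (cationic Ir–phosphinooxazoline catalyst, H2 50 bar, CH2Cl2, rt) gives 4-hydroxy-3-[(2R)-1-(4-hydroxy-3,5-dimethoxyphenyl)propan-2-yl]-5-methoxybenzaldehyde F2 with the methyl-bearing centre already set. Benzylic dehydrogenation of the 4-hydroxybenzyl CH2 with DDQ (1.1 equiv, dioxane, 0 °C → rt) then generates the same p-quinone methide 7, which closes trans by oxa-1,6-addition. The fallback returns to the route at 8.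

Step 5 (Julia–Kocienski olefination). Risks are incomplete E-selectivity and base-induced opening of the 2-(4-hydroxyaryl) ring while the aldehyde still activates O1 as a leaving group. Fallback, setting out from 8: Wittig olefination with ethylidenetriphenylphosphorane (EtPPh3Br, KHMDS, THF, −78 → 0 °C) gives a Z-rich propenyl mixture whose main component is 4-[(2S,3S)-7-methoxy-3-methyl-5-[(Z)-prop-1-en-1-yl]-2,3-dihydro-1-benzofuran-2-yl]-2,6-dimethoxyphenol F3. Thermodynamic Z → E equilibration with PdCl2(MeCN)2 (10 mol %, CH2Cl2, rt) converts it to the (E)-isomer, returning to the route at 10.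

Step 2 (Cu-catalysed β-borylation). Risks are interference of the free phenol with the copper alkoxide cycle and incomplete regiocontrol on the very electron-rich aryl alkyne. Fallback, setting out from 1 and avoiding 3 and 4: Suzuki–Miyaura coupling of 1 with potassium (E)-prop-1-enyltrifluoroborate (Pd(dppf)Cl2, K2CO3, THF/H2O, 70 °C) gives (E)-2,6-dimethoxy-4-(prop-1-en-1-yl)phenol F1. Mizoroki–Heck arylation of this styrene with 5 (Pd(OAc)2, Bu4NCl, K2CO3, DMF, 80 °C) then gives the stilbene. Syn-carbopalladation (aryl to the methyl-bearing carbon, palladium benzylic) followed by syn-β-hydride elimination delivers the (E)-α-methylstilbene as the main product, and the 1,1-diaryl regioisomer is removed by chromatography. The fallback returns to the route at 6.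

**Further compounds**

F1 | step 2 | (E)-2,6-dimethoxy-4-(prop-1-en-1-yl)phenol | C/C=C/c1cc(OC)c(O)c(OC)c1
F2 | step 4 | 4-hydroxy-3-[(2R)-1-(4-hydroxy-3,5-dimethoxyphenyl)propan-2-yl]-5-methoxybenzaldehyde | O=Cc1cc(OC)c(O)c(c1)[C@H](C)Cc1cc(OC)c(O)c(OC)c1
F3 | step 5 | 4-[(2S,3S)-7-methoxy-3-methyl-5-[(Z)-prop-1-en-1-yl]-2,3-dihydro-1-benzofuran-2-yl]-2,6-dimethoxyphenol | C/C=C\c1cc(OC)c2c(c1)[C@H](C)[C@@H](c1cc(OC)c(O)c(OC)c1)O2
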